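**Retrosynthetic overview**
1. Clerodane numbering: ring A = C1–C4, C5, C10. Ring B = C5–C10. C17, C18, C19 and C20 sit on C8, C4, C5 and C9, and the side chain C11–C16 sits on C9. Endgame: the diosphenol and C4=C18 come from a C3 ketone (C2 aminomethylene block, Mannich methylenation at C4, singlet-oxygen cleavage). The C7 acetate comes from a C7 ketone, and C19 from cuprate addition to a C5=C6–C7=O enone (cis fusion).
2. Key disconnection (C5–C10 and C6–C7): the bicyclic enone comes from a monocyclic cyclobutanone by rhodium-catalysed C–C activation and alkyne insertion. Ring B grows from four to six atoms (C5 and C6 are inserted) and ring A closes in the same operation.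
3. Enabling feature: the strained four-membered ketone ring C7(=O)–C8–C9–C10. Its acyl bond C7–C10 carries on C10 a four-carbon tether (C1–C4) that ends in the alkyne C5≡C6. C8, C9 and C10 are already stereodefined and are carried through.
4. The cyclobutanone comes from a stereospecific [2+2] cycloaddition of a chiral propionamide-derived keteniminium salt (C7, C8, C17) to an E-trisubstituted alkene (C9=C10). That alkene is made by B-alkyl Suzuki coupling of a vinyl iodide from (R)-citronellic acid (C9–C16; C20 from AlMe3) with a C1–C6 enyne from acrolein.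
5. Order of ring formation: cyclobutane (step 10), then rings A and B together (step 11).

Key step: step 11

Convention: β is the face of ring B that bears H-10 and C19 in the target, and α is the opposite face. TBS = tert-butyldimethylsilyl, TMS = trimethylsilyl.
Assumption: the antipodes of the pyrrolidine auxiliary (step 10) and of DTBM-SEGPHOS (step 11) are taken to match the drawn configuration. If the sense of induction proves opposite, the mirror-image controller is used.

Step 1
Reactants: 1 (R)-citronellic acid
Product: 2 tert-butyl (3R)-3,7-dimethyloct-6-enoate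
Conditions: Boc2O, DMAP (cat.), t-BuOH, 30 °C
Reagents that add atoms: di-tert-butyl dicarbonate CC(C)(C)OC(=O)OC(=O)OC(C)(C)C
Why: DMAP-catalysed mixed-anhydride esterification installs an acid-labile tert-butyl ester under neutral conditions that leave the alkene and the C13 stereocentre (taken from the chiral pool) untouched.

Step 2
Reactants: 2 tert-butyl (3R)-3,7-dimethyloct-6-enoate
Product: 3 tert-butyl (3R)-3-methyl-6-oxohexanoate
Conditions: O3, CH2Cl2, −78 °C; then Me2S, −78 °C → rt
Reagents that add atoms: ozone [O-][O+]=O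
Why: Ozonolysis with reductive work-up cleaves the only C=C bond and leaves the aldehyde carbon that becomes C9.

Step 3
Reactants: 3 tert-butyl (3R)-3-methyl-6-oxohexanoate
Product: 4 tert-butyl (3R)-3-methylhept-6-ynoate
Conditions: dimethyl (1-diazo-2-oxopropyl)phosphonate, K2CO3, MeOH, 0 °C → rt
Reagents that add atoms: dimethyl (1-diazo-2-oxopropyl)phosphonate COP(=O)(OC)C(=[N+]=[N-])C(C)=O
Why: Ohira–Bestmann (Seyferth–Gilbert) homologation turns the unbranched aldehyde into the terminal alkyne C9≡C10 under carbonate conditions that the tert-butyl ester and the remote stereocentre tolerate.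

Step 4
Reactants: 4 tert-butyl (3R)-3-methylhept-6-ynoate
Product: 6 tert-butyl (3R,6E)-7-iodo-3,6-dimethylhept-6-enoate, via alkenylalane 5 (not isolated)
Conditions: AlMe3, Cp2ZrCl2 (cat.), H2O (1 equiv), CH2Cl2, −25 °C; then I2, THF, −25 → 0 °C
Reagents that add atoms: trimethylaluminium C[Al](C)C; iodine II
Why: Zirconium-catalysed Negishi carboalumination adds methyl (C20) and aluminium syn across the alkyne with methyl on the internal carbon, iodinolysis proceeds with retention to fix the E geometry that later encodes the C9/C10 relationship, and the low-temperature water-accelerated variant should spare the hindered ester.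

Step 5
Reactants: 7 acrolein; 8 3-bromo-1-(trimethylsilyl)prop-1-yne
Product: 10 rac-6-(trimethylsilyl)hex-1-en-5-yn-3-ol, via propargylzinc bromide 9 (not isolated)
Conditions: Zn dust, THF, 0 °C → rt; then 1 M HCl
Reagents that add atoms: none
Why: In this Barbier-type propargylation the silyl cap steers the ambident zinc reagent to the homopropargylic alcohol, and organozinc reagents add 1,2 to acrolein.

Step 6
Reactants: 10 rac-6-(trimethylsilyl)hex-1-en-5-yn-3-ol
Product: 11 (3S)-6-(trimethylsilyl)hex-1-en-5-yn-3-ol
Conditions: Ti(OiPr)4 (cat.), D-(−)-diisopropyl tartrate (cat.), t-BuOOH (0.6 equiv), 4 Å MS, CH2Cl2, −20 °C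
Reagents that add atoms: none
Why: In the Sharpless kinetic resolution with the D-(−)-tartrate the (R)-1-alken-3-ol is epoxidised faster, so the (S)-alcohol (future 3α-oxygen) is recovered, as the face-selection mnemonic predicts.

Step 7
Reactants: 11 (3S)-6-(trimethylsilyl)hex-1-en-5-yn-3-ol
Product: 12 (3S)-3-(TBS-oxy)-6-(trimethylsilyl)hex-1-en-5-yne
Conditions: TBSCl, imidazole, DMF, rt
Reagents that add atoms: tert-butyldimethylsilyl chloride CC(C)(C)[Si](C)(C)Cl
Why: Imidazole-promoted silylation protects the secondary alcohol without touching its stereocentre.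

Step 8
Reactants: 12 (3S)-3-(TBS-oxy)-6-(trimethylsilyl)hex-1-en-5-yne; 6 tert-butyl (3R,6E)-7-iodo-3,6-dimethylhept-6-enoate
Product: 14 tert-butyl (3R,6E,10R)-10-(TBS-oxy)-3,6-dimethyl-13-(trimethylsilyl)tridec-6-en-12-ynoate, via B-alkyl-9-BBN adduct 13 (not isolated)
Conditions: 9-BBN, THF, rt; then 6, Pd(dppf)Cl2 (cat.), AsPh3 (cat.), Cs2CO3, DMF/H2O, rt
Reagents that add atoms: none
Why: In this B-alkyl Suzuki–Miyaura coupling 9-BBN hydroborates the monosubstituted alkene anti-Markovnikov much faster than the silyl-capped alkyne, and the sp3–sp2 coupling (C1–C10) keeps the geometry of the vinyl iodide.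

Step 9
Reactants: 15 (2S,5S)-2,5-dimethylpyrrolidine; 16 propanoyl chloride
Product: 17 1-[(2S,5S)-2,5-dimethylpyrrolidin-1-yl]propan-1-one
Conditions: aq. NaOH, CH2Cl2, 0 °C
Reagents that add atoms: none
Why: Schotten–Baumann N-acylation gives the C2-symmetric tertiary amide that serves as the chiral methylketene equivalent.

Step 10
Reactants: 17 1-[(2S,5S)-2,5-dimethylpyrrolidin-1-yl]propan-1-one; 14 enyne ester
Product: 20 all-cis cyclobutanone, via keteniminium triflate 18 (not isolated), via cyclobutaniminium triflate 19 (not isolated)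
Conditions: 17, Tf2O, 2,6-di-tert-butyl-4-methylpyridine, ClCH2CH2Cl, −25 °C; then 14, 40–60 °C; then aq. NaHCO3, 60 °C
Reagents that add atoms: water O
Why: In this keteniminium–olefin [2+2] cycloaddition the electrophilic central carbon (C7) bonds to the less substituted alkene carbon C10 and C8 closes onto the incipient tertiary cation at C9, the addition is suprafacial so that the E geometry places the C1 tether and C20 cis, the C2-symmetric pyrrolidine shields one face of the cumulene and so selects the alkene face (absolute configuration of C9 and C10), the C8 methyl should arrive cis to C20 and is in any case epimerisable, and the far less nucleophilic silyl-capped alkyne should not compete.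

Step 11
Reactants: 20 all-cis cyclobutanone
Product: 21 bicyclic 6-(trimethylsilyl)-5-en-7-one
Conditions: [Rh(cod)2]BF4 (5 mol %), (R)-DTBM-SEGPHOS (6 mol %), 1,4-dioxane, 40–80 °C
Reagents that add atoms: none
Why: The alkyne first binds the cationic monovalent rhodium centre and so steers oxidative addition into the adjacent, strained acyl–carbon bond C7–C10 of the four-membered ring, giving a rhodacyclopentanone (Rh, C7, C8, C9, C10). Syn migratory insertion of C5≡C6 into the Rh–C10 bond closes ring A in a 6-exo-dig mode, and acyl–vinyl reductive elimination (C6–C7) from the seven-membered rhodacycle closes ring B, so that C5 and C6 end up inserted into the old C7–C10 bond and the four-membered ring becomes the six-membered enone. The closest known reaction type is the rhodium-catalysed cut-and-sew carboacylation of tethered alkynes and alkenes by cyclobutanones and benzocyclobutenones, which includes saturated cyclobutanones tethered at the alpha carbon with DTBM-SEGPHOS under mild heating. No new stereocentre is created: C10 is carried over with retention because oxidative addition and insertion both occur at the front of the C10 bond, and C3, C8, C9 and C13 are spectators, so the E-alkene information stored in the cyclobutane becomes the C9/C10 relationship of ring B. The step needs site selectivity (C7–C10 over C7–C8), secured by the tether because insertion into C7–C8 is reversible and finds no partner, and chemoselectivity over decarbonylation and alkyne oligomerisation, secured by the bulky electron-rich bisphosphine, the mild temperature and the silyl cap on C6.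

Step 12
Reactants: 21 bicyclic 6-(trimethylsilyl)-5-en-7-one
Product: 23 cis-decalone with the C19 methyl on C5, via alpha-silyl ketone 22 (not isolated)
Conditions: Me2CuLi (CuI, MeLi), Et2O, −40 → 0 °C; aq. NH4Cl; then K2CO3 (cat.), MeOH, rt
Reagents that add atoms: lithium dimethylcuprate [Li+].C[Cu-]C
Why: Gilman cuprate 1,4-addition to the alpha-silyl enone should deliver methyl to C5 from the β face, anti to the pseudo-axial C10–C1 bond and away from the 3α-silyloxy group, which gives the cis fusion usual for octalones, and methanolic carbonate then removes the alpha-silyl group and equilibrates C8 to the equatorial α-methyl epimer.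

Step 13
Reactants: 23 cis-decalone
Product: 24 7β-alcohol
Conditions: SmI2, H2O, THF, 0 °C → rt
Reagents that add atoms: none
Why: Single-electron (ketyl) reduction with SmI2/H2O should give the thermodynamically preferred equatorial 7β-alcohol, whereas hydride reagents would be pushed onto the equatorial trajectory by the two α-axial groups (C4 on C5 and C20 on C9).

Step 14
Reactants: 24 7β-alcohol
Product: 25 7β-acetate
Conditions: Ac2O, pyridine, DMAP (cat.), CH2Cl2, rt
Reagents that add atoms: acetic anhydride CC(=O)OC(C)=O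
Why: DMAP-catalysed acetylation of the only free hydroxyl installs the final C7 ester with retention.

Step 15
Reactants: 25 7β-acetate
Product: 26 3α-alcohol
Conditions: HF·pyridine, THF, 0 °C → rt
Reagents that add atoms: none
Why: Fluoride-mediated desilylation under mildly acidic conditions frees the C3 hydroxyl without harming the acetate or the tert-butyl ester.

Step 16
Reactants: 26 3α-alcohol
Product: 27 C3 ketone
Conditions: Dess–Martin periodinane, CH2Cl2, rt
Reagents that add atoms: none
Why: Dess–Martin oxidation converts the secondary alcohol into the ketone under neutral conditions and erases the auxiliary C3 stereocentre.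

Step 17
Reactants: 27 C3 ketone
Product: 28 (E)-2-(dimethylaminomethylene) 3-ketone
Conditions: t-BuOCH(NMe2)2, toluene, 80 °C
Reagents that add atoms: tert-butoxybis(dimethylamino)methane CN(C)C(OC(C)(C)C)N(C)C
Why: Condensation with Bredereck's reagent should occur at the less hindered alpha-methylene C2 (C4 is neopentyl), which blocks C2 and installs the latent C2 carbonyl.

Step 18
Reactants: 28 (E)-2-(dimethylaminomethylene) 3-ketone
Product: 30 4-(dimethylaminomethyl) Mannich base, via aminosiloxydiene 29 (not isolated)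
Conditions: TBSOTf, Et3N, CH2Cl2, −78 → 0 °C; then Me2N=CH2 I, CH2Cl2, 0 °C → rt; aq. NaHCO3
Reagents that add atoms: dimethylmethyleneammonium iodide C=[N+](C)C.[I-]
Why: Soft enolisation can now go only towards C4 and gives a 1-amino-3-siloxydiene whose terminal carbon C4 attacks Eschenmoser's salt (Mannich reaction), and the new C4 centre is erased in the next step.

Step 19
Reactants: 30 4-(dimethylaminomethyl) Mannich base
Product: 32 4-methylene enaminone, via ammonium iodide 31 (not isolated)
Conditions: MeI, CH2Cl2, rt; then sat. aq. NaHCO3, rt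
Reagents that add atoms: none
Why: Quaternisation of the aliphatic amine (the vinylogous amide nitrogen is not nucleophilic) and Hofmann-type E1cB elimination give the exocyclic methylene C4=C18, the only possible alkene because C5 bears no hydrogen.

Step 20
Reactants: 32 4-methylene enaminone
Product: 34 diosphenol tert-butyl ester, via 2,3-diketone 33 (not isolated)
Conditions: O2, tetraphenylporphyrin (cat.), hν (visible), CH2Cl2, −78 °C → rt
Reagents that add atoms: dioxygen O=O
Why: In this enaminone photooxygenation singlet oxygen adds [2+2] to the electron-rich aminomethylene C=C, the dioxetane cleaves to the 2,3-dione and DMF, the dione enolises towards C1 (the only neighbour with hydrogen), and the electron-poor exocyclic enone stays inert.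

Step 21
Reactants: 34 diosphenol tert-butyl ester
Product: 35 target acid CNP0257844.1
Conditions: CF3CO2H, CH2Cl2, 0 °C
Reagents that add atoms: none
Why: Acidolysis of the tert-butyl ester (E1 loss of isobutene) frees the acid under conditions that the acetate, the diosphenol and the methylene ketone should tolerate.

**Compound list**
1 | (R)-citronellic acid, (3R)-3,7-dimethyloct-6-enoic acid | CC(C)=CCC[C@@H](C)CC(=O)O | starting material
2 | tert-butyl (3R)-3,7-dimethyloct-6-enoate | CC(C)=CCC[C@@H](C)CC(=O)OC(C)(C)C | intermediate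
3 | tert-butyl (3R)-3-methyl-6-oxohexanoate | O=CCC[C@@H](C)CC(=O)OC(C)(C)C | intermediate
4 | tert-butyl (3R)-3-methylhept-6-ynoate | C#CCC[C@@H](C)CC(=O)OC(C)(C)C | intermediate
5 | dimethyl[(E)-alkenyl]alane from syn methylalumination of 4 | C[Al](C)/C=C(\C)CC[C@@H](C)CC(=O)OC(C)(C)C | intermediate
6 | tert-butyl (3R,6E)-7-iodo-3,6-dimethylhept-6-enoate | I/C=C(\C)CC[C@@H](C)CC(=O)OC(C)(C)C | intermediate
7 | acrolein | C=CC=O | starting material
8 | 3-bromo-1-(trimethylsilyl)prop-1-yne | C[Si](C)(C)C#CCBr | starting material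
9 | [3-(trimethylsilyl)prop-2-ynyl]zinc bromide | C[Si](C)(C)C#CC[Zn]Br | intermediate
10 | rac-6-(trimethylsilyl)hex-1-en-5-yn-3-ol | C[Si](C)(C)C#CCC(O)C=C | intermediate
11 | (3S)-6-(trimethylsilyl)hex-1-en-5-yn-3-ol | C[Si](C)(C)C#CC[C@H](O)C=C | intermediate
12 | (3S)-3-(TBS-oxy)-6-(trimethylsilyl)hex-1-en-5-yne | C[Si](C)(C)C#CC[C@H](O[Si](C)(C)C(C)(C)C)C=C | intermediate
13 | B-alkyl-9-BBN adduct of 12 (boron on C1) | C[Si](C)(C)C#CC[C@H](O[Si](C)(C)C(C)(C)C)CCB1C2CCCC1CCC2 | intermediate
14 | tert-butyl (3R,6E,10R)-10-(TBS-oxy)-3,6-dimethyl-13-(trimethylsilyl)tridec-6-en-12-ynoate | C[Si](C)(C)C#CC[C@H](O[Si](C)(C)C(C)(C)C)CC/C=C(\C)CC[C@@H](C)CC(=O)OC(C)(C)C | intermediate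
15 | (2S,5S)-2,5-dimethylpyrrolidine | C[C@H]1CC[C@H](C)N1 | starting material
16 | propanoyl chloride | CCC(=O)Cl | starting material
17 | 1-[(2S,5S)-2,5-dimethylpyrrolidin-1-yl]propan-1-one | CCC(=O)N1[C@@H](C)CC[C@@H]1C | intermediate
18 | methylketene-derived keteniminium triflate | CC=C=[N+]1[C@@H](C)CC[C@@H]1C.[O-]S(=O)(=O)C(F)(F)F | intermediate
19 | cyclobutaniminium triflate (iminium form of 20) | C[Si](C)(C)C#CC[C@H](O[Si](C)(C)C(C)(C)C)CC[C@@H]1[C@@](C)(CC[C@@H](C)CC(=O)OC(C)(C)C)[C@H](C)C1=[N+]2[C@@H](C)CC[C@@H]2C.[O-]S(=O)(=O)C(F)(F)F | intermediate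
20 | cyclobutanone (C7=O) with 8α-methyl, 9α-methyl, 9β-[(3R)-5-tert-butoxy-3-methyl-5-oxopentyl], 10β-H and 10α-[(3R)-3-(TBS-oxy)-6-(trimethylsilyl)hex-5-ynyl] (C17, C20 and the tether all cis) | C[Si](C)(C)C#CC[C@H](O[Si](C)(C)C(C)(C)C)CC[C@@H]1[C@@](C)(CC[C@@H](C)CC(=O)OC(C)(C)C)[C@H](C)C1=O | intermediate
21 | bicyclic enone: C5=C6(TMS)–C7=O, 3α-OTBS, 8α-methyl, 9α-methyl, 9β side chain (13R, tert-butyl ester), 10β-H | C1[C@H](O[Si](C)(C)C(C)(C)C)CC[C@@H]2[C@@](C)(CC[C@@H](C)CC(=O)OC(C)(C)C)[C@H](C)C(=O)C([Si](C)(C)C)=C12 | intermediate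
22 | 6-(trimethylsilyl) cis-decalone, 5β-methyl, C6 configuration not assigned | C1[C@H](O[Si](C)(C)C(C)(C)C)CC[C@@H]2[C@@](C)(CC[C@@H](C)CC(=O)OC(C)(C)C)[C@H](C)C(=O)C([Si](C)(C)C)[C@]12C | intermediate
23 | cis-decalone: 5β-methyl, 10β-H, C7 ketone, 3α-OTBS, 8α- and 9α-methyl | C1[C@H](O[Si](C)(C)C(C)(C)C)CC[C@@H]2[C@@](C)(CC[C@@H](C)CC(=O)OC(C)(C)C)[C@H](C)C(=O)C[C@]12C | intermediate
24 | 7β-alcohol of 23 | C1[C@H](O[Si](C)(C)C(C)(C)C)CC[C@@H]2[C@@](C)(CC[C@@H](C)CC(=O)OC(C)(C)C)[C@H](C)[C@@H](O)C[C@]12C | intermediate
25 | 7β-acetate, 3α-OTBS | C1[C@H](O[Si](C)(C)C(C)(C)C)CC[C@@H]2[C@@](C)(CC[C@@H](C)CC(=O)OC(C)(C)C)[C@H](C)[C@@H](OC(C)=O)C[C@]12C | intermediate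
26 | 7β-acetate, 3α-alcohol | C1[C@H](O)CC[C@@H]2[C@@](C)(CC[C@@H](C)CC(=O)OC(C)(C)C)[C@H](C)[C@@H](OC(C)=O)C[C@]12C | intermediate
27 | 7β-acetoxy 3-ketone | C1C(=O)CC[C@@H]2[C@@](C)(CC[C@@H](C)CC(=O)OC(C)(C)C)[C@H](C)[C@@H](OC(C)=O)C[C@]12C | intermediate
28 | (E)-2-(dimethylaminomethylene) 3-ketone | C1C(=O)/C(=C/N(C)C)C[C@@H]2[C@@](C)(CC[C@@H](C)CC(=O)OC(C)(C)C)[C@H](C)[C@@H](OC(C)=O)C[C@]12C | intermediate
29 | 3-(TBS-oxy)-3-ene of 28 (1-amino-3-siloxydiene) | C1=C(O[Si](C)(C)C(C)(C)C)/C(=C/N(C)C)C[C@@H]2[C@@](C)(CC[C@@H](C)CC(=O)OC(C)(C)C)[C@H](C)[C@@H](OC(C)=O)C[C@]12C | intermediate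
30 | 4-(dimethylaminomethyl) derivative of 28, C4 configuration not assigned | CN(C)CC1C(=O)/C(=C/N(C)C)C[C@@H]2[C@@](C)(CC[C@@H](C)CC(=O)OC(C)(C)C)[C@H](C)[C@@H](OC(C)=O)C[C@]12C | intermediate
31 | trimethylammonium iodide of 30 | C[N+](C)(C)CC1C(=O)/C(=C/N(C)C)C[C@@H]2[C@@](C)(CC[C@@H](C)CC(=O)OC(C)(C)C)[C@H](C)[C@@H](OC(C)=O)C[C@]12C.[I-] | intermediate
32 | 4-methylene (E)-2-(dimethylaminomethylene) 3-ketone | C=C1C(=O)/C(=C/N(C)C)C[C@@H]2[C@@](C)(CC[C@@H](C)CC(=O)OC(C)(C)C)[C@H](C)[C@@H](OC(C)=O)C[C@]12C | intermediate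
33 | 4-methylene 2,3-diketone | C=C1C(=O)C(=O)C[C@@H]2[C@@](C)(CC[C@@H](C)CC(=O)OC(C)(C)C)[C@H](C)[C@@H](OC(C)=O)C[C@]12C | intermediate
34 | tert-butyl ester of the target (2-hydroxy-1-en-3-one, 4-methylene) | C=C1C(=O)C(O)=C[C@@H]2[C@@](C)(CC[C@@H](C)CC(=O)OC(C)(C)C)[C@H](C)[C@@H](OC(C)=O)C[C@]12C | intermediate
35 | CNP0257844.1: (13R)-7β-acetoxy-2-hydroxy-3-oxo-5β,10β-cis-17α,20α-cleroda-1,4(18)-dien-15-oic acid | C=C1C(=O)C(O)=C[C@@H]2[C@@](C)(CC[C@@H](C)CC(=O)O)[C@H](C)[C@@H](OC(C)=O)C[C@]12C | target

**Step count**
Total: 21 steps. Longest linear sequence: 17 steps (steps 1–4, 8, 10–21).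

**Steps most likely to fail**

Step 11 (C–C activation and alkyne insertion). The rhodacyclopentanone may lose CO and collapse to a cyclopropane. Oxidative addition at the hindered C7–C10 bond may be too slow. The alkyne may be consumed by oligomerisation.

Step 10 (keteniminium [2+2]). Facial selectivity on an acyclic trisubstituted alkene may be poor. The silylalkyne may compete as the 2π partner. The tert-butyl ester may be lost to the acidic triflate salts.

Step 12 (cuprate addition). Both faces of C5 are flanked by a substituent on the quaternary C9, so the addition may be sluggish or may show poor facial selectivity (trans fusion).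
- The fallback sets out from 20 and comes back at 24.
- AgNO3-catalysed protiodesilylation of the alkyne in aqueous acetone gives the terminal-alkyne cyclobutanone F1.
- The ring expansion of step 11 gives the unsilylated enone F2.
- Corey–Bakshi–Shibata reduction, with the oxazaborolidine antipode that delivers hydride to the α face, gives the 7β-allylic alcohol F3.
- Hydroxyl-directed Simmons–Smith cyclopropanation (Et2Zn, CH2I2) places the methylene on the β face of C5=C6 and gives the cyclopropane F4.
- Hydrogenolysis of the least hindered cyclopropane bond C6–CH2 (H2, PtO2, AcOH) turns the methylene into the 5β-methyl group and gives 24. C5 is thus tied to C7 by direction rather than by substrate conformation.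

**Further compounds**
F1 | step 12 | terminal-alkyne cyclobutanone | C#CC[C@H](O[Si](C)(C)C(C)(C)C)CC[C@@H]1[C@@](C)(CC[C@@H](C)CC(=O)OC(C)(C)C)[C@H](C)C1=O
F2 | step 12 | unsilylated bicyclic 5-en-7-one | C1[C@H](O[Si](C)(C)C(C)(C)C)CC[C@@H]2[C@@](C)(CC[C@@H](C)CC(=O)OC(C)(C)C)[C@H](C)C(=O)C=C12
F3 | step 12 | 7β-allylic alcohol | C1[C@H](O[Si](C)(C)C(C)(C)C)CC[C@@H]2[C@@](C)(CC[C@@H](C)CC(=O)OC(C)(C)C)[C@H](C)[C@@H](O)C=C12
F4 | step 12 | 5β,6β-methano (cyclopropane) 7β-alcohol | C1[C@H](O[Si](C)(C)C(C)(C)C)CC[C@@H]2[C@@](C)(CC[C@@H](C)CC(=O)OC(C)(C)C)[C@H](C)[C@@H](O)[C@H]3C[C@@]123
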